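**Plan**

- Retrosynthesis: after removal of two silyl ethers, ring B (the chlorinated benzoyl ring) is cut at C3–C4 and C5–C6. This returns C4(OMe)–C5(H) to 1,1-dimethoxyethene and, with CO2 put back across C3 and C6, the other four carbons to a 2-pyrone.
- Enabling feature: C3(Cl), C2(OH), C1(ester) and C6(CH3) of ring B are C3, C4, C5 and C6 of a 4-hydroxy-6-methyl-2-pyrone-5-carboxylate. Pyrone C3 is its only nucleophilic carbon and takes the chlorine before ring B exists; pyrone C6 is the electrophilic terminus and fixes OMe para to the ester.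
- The pyrone is cut at C4–C5 and O1–C2 into malonyl dichloride and the acetoacetate of ring A; that ester is cut at the acyl–O bond into methyl orsellinate and acetylketene.
- Forward: ring A is bought complete. Its 4-OH is acetoacetylated, the pyrone ring is closed, chlorinated and silylated, ring B is made from it by cycloaddition with loss of CO2 and methanol, and the silyl groups are removed.
- Stereochemistry: the target has no stereocentre; only regiochemistry has to be controlled, and it follows from the polarity of the pyrone and the ketene acetal.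

Key step: step 5

Remark: ring A is the methyl orsellinate ring, ring B the chlorinated acyl ring numbered from the ester-bearing carbon (C1; OH at C2, Cl at C3, OMe at C4, H at C5, CH3 at C6). The pyrone is numbered O1, C2 (C=O), C3 to C6. Nothing in the target needs a configuration to be set.

**Route**

Step 1
Reactants: 1 methyl orsellinate; 2 2,2,6-trimethyl-4H-1,3-dioxin-4-one
Product: 4 methyl 2-hydroxy-6-methyl-4-[(3-oxobutanoyl)oxy]benzoate, via acetylketene 3 (not isolated)
Conditions: 2 (1.2 equiv), xylenes, 130 °C, acetone distilled off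
Reagents that add atoms: none
Why: Thermal retro-hetero-Diels–Alder fragmentation of the dioxinone releases acetylketene, which acetoacetylates the free 4-OH of 1, while the 2-OH is hydrogen-bonded to and flanked by the ester and should stay unacylated with a small excess of 2.

Step 2
Reactants: 4 methyl 2-hydroxy-6-methyl-4-[(3-oxobutanoyl)oxy]benzoate; 5 malonyl dichloride
Product: 7 3-hydroxy-4-(methoxycarbonyl)-5-methylphenyl 4-hydroxy-6-methyl-2-oxo-2H-pyran-5-carboxylate, via C-malonylated acid chloride 6 (not isolated)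
Conditions: 5 (1.05 equiv), CH2Cl2, 0 °C to 40 °C, N2 sweep
Reagents that add atoms: none
Why: This is the condensation of a beta-keto ester with malonyl dichloride to a 4-hydroxy-2-pyrone, in which the enol carbon of 4 is C-acylated, the enolized acetyl oxygen closes the lactone on the second acid chloride, and without base the chelated phenol of ring A should not compete.

Step 3
Reactants: 7 3-hydroxy-4-(methoxycarbonyl)-5-methylphenyl 4-hydroxy-6-methyl-2-oxo-2H-pyran-5-carboxylate
Product: 8 3-hydroxy-4-(methoxycarbonyl)-5-methylphenyl 3-chloro-4-hydroxy-6-methyl-2-oxo-2H-pyran-5-carboxylate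
Conditions: N-chlorosuccinimide (1.05 equiv), MeCN, 0 °C to rt
Reagents that add atoms: N-chlorosuccinimide, O=C1CCC(=O)N1Cl
Why: In this electrophilic chlorination of a vinylogous acid, pyrone C3 lies between the enol and the lactone carbonyl and is far more nucleophilic than any position of the ester-deactivated ring A, so one equivalent of reagent should chlorinate C3 alone.

Step 4
Reactants: 8 3-hydroxy-4-(methoxycarbonyl)-5-methylphenyl 3-chloro-4-hydroxy-6-methyl-2-oxo-2H-pyran-5-carboxylate
Product: 9 3-(tert-butyldimethylsilyloxy)-4-(methoxycarbonyl)-5-methylphenyl 4-(tert-butyldimethylsilyloxy)-3-chloro-6-methyl-2-oxo-2H-pyran-5-carboxylate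
Conditions: TBSOTf (2.4 equiv), 2,6-lutidine (3 equiv), CH2Cl2, −78 °C to 0 °C; non-aqueous isolation (pentane, filtration), used crude
Reagents that add atoms: tert-butyldimethylsilyl trifluoromethanesulfonate (TBSOTf), CC(C)(C)[Si](C)(C)OS(=O)(=O)C(F)(F)F
Why: O-Silylation with a silyl triflate and a hindered non-nucleophilic base caps the acidic pyrone 4-OH and the chelated phenol without touching the aryl ester, and the mobile silyl group on the pyrone should settle on O4, which keeps the 2-pyrone diene.

Step 5
Reactants: 9 3-(tert-butyldimethylsilyloxy)-4-(methoxycarbonyl)-5-methylphenyl 4-(tert-butyldimethylsilyloxy)-3-chloro-6-methyl-2-oxo-2H-pyran-5-carboxylate; 10 1,1-dimethoxyethene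
Product: 13 methyl 2-(tert-butyldimethylsilyloxy)-4-{[2-(tert-butyldimethylsilyloxy)-3-chloro-4-methoxy-6-methylbenzoyl]oxy}-6-methylbenzoate, via bridged lactone cycloadduct 11 (not isolated), via gem-dimethoxycyclohexadiene 12 (not isolated)
Conditions: 10 (5 equiv), 4 Å molecular sieves, toluene, 110 °C, sealed tube
Reagents that add atoms: none
Why: Proposed new method: 1,1-dimethoxyethene adds across C3 and C6 of the 2-pyrone of 9 in an inverse-electron-demand Diels–Alder reaction, a concerted but asynchronous (4+2) cycloaddition in which the bond from the ketene acetal CH2 to C6 runs ahead, giving bridged lactone 11; retro-Diels–Alder loss of CO2 gives diene 12, and elimination of methanol from its ketal carbon and the neighbouring CH2 makes ring B aromatic. The closest known reaction type is the thermal conversion of 2-pyrone-5-carboxylates with 1,1-dialkoxyethenes into 4-alkoxybenzoates, and the label is used because a pyrone with a donor silyloxy group at C4 and chlorine at C3 has not been shown in it. Ring B is closed intermolecularly by the cycloaddition, which forms its C3–C4 and C5–C6 bonds in one operation, so no cyclization of a chain is involved. No stereocentre remains in 13; the two bridgehead centres of 11 arise as a racemate and vanish with CO2. The step needs regioselectivity: C6 is beta to the C5 ester and vinylogous to the lactone carbonyl and holds the large LUMO coefficient, whereas C3 is the terminus of a silyl enol ether, so the nucleophilic CH2 should bond to C6 and place OMe para to the ester and next to chlorine. The C5 ester and the C3 chlorine lower the LUMO against the donor at C4, and the molecular sieves take up methanol so that unreacted 9 keeps its silyl group.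

Step 6
Reactants: 13 methyl 2-(tert-butyldimethylsilyloxy)-4-{[2-(tert-butyldimethylsilyloxy)-3-chloro-4-methoxy-6-methylbenzoyl]oxy}-6-methylbenzoate
Product: 14 methyl 4-[(3-chloro-2-hydroxy-4-methoxy-6-methylbenzoyl)oxy]-2-hydroxy-6-methylbenzoate
Conditions: HF·pyridine, pyridine, THF, 0 °C to rt
Reagents that add atoms: none
Why: Fluoride-mediated cleavage of aryl silyl ethers under buffered, non-basic conditions frees both chelated phenols and should leave the aryl ester between the rings and the methyl ester intact.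

**Compound list**

1 | methyl orsellinate (methyl 2,4-dihydroxy-6-methylbenzoate) | COC(=O)c1c(C)cc(O)cc1O | starting material
2 | 2,2,6-trimethyl-4H-1,3-dioxin-4-one | CC1=CC(=O)OC(C)(C)O1 | starting material
3 | acetylketene, formed in the flask in step 1 | CC(=O)C=C=O | intermediate
4 | methyl 2-hydroxy-6-methyl-4-[(3-oxobutanoyl)oxy]benzoate | COC(=O)c1c(C)cc(OC(=O)CC(C)=O)cc1O | intermediate
5 | malonyl dichloride | O=C(Cl)CC(Cl)=O | starting material
6 | 3-hydroxy-4-(methoxycarbonyl)-5-methylphenyl 2-acetyl-5-chloro-3,5-dioxopentanoate, formed in the flask in step 2 (enolizable methine, no defined configuration) | COC(=O)c1c(C)cc(OC(=O)C(C(C)=O)C(=O)CC(Cl)=O)cc1O | intermediate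
7 | 3-hydroxy-4-(methoxycarbonyl)-5-methylphenyl 4-hydroxy-6-methyl-2-oxo-2H-pyran-5-carboxylate | CC1=C(C(=O)Oc2cc(C)c(C(=O)OC)c(O)c2)C(O)=CC(=O)O1 | intermediate
8 | 3-hydroxy-4-(methoxycarbonyl)-5-methylphenyl 3-chloro-4-hydroxy-6-methyl-2-oxo-2H-pyran-5-carboxylate | CC1=C(C(=O)Oc2cc(C)c(C(=O)OC)c(O)c2)C(O)=C(Cl)C(=O)O1 | intermediate
9 | 3-(tert-butyldimethylsilyloxy)-4-(methoxycarbonyl)-5-methylphenyl 4-(tert-butyldimethylsilyloxy)-3-chloro-6-methyl-2-oxo-2H-pyran-5-carboxylate | CC1=C(C(=O)Oc2cc(C)c(C(=O)OC)c(O[Si](C)(C)C(C)(C)C)c2)C(O[Si](C)(C)C(C)(C)C)=C(Cl)C(=O)O1 | intermediate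
10 | 1,1-dimethoxyethene | C=C(OC)OC | starting material
11 | 3-(tert-butyldimethylsilyloxy)-4-(methoxycarbonyl)-5-methylphenyl 5-(tert-butyldimethylsilyloxy)-4-chloro-8,8-dimethoxy-1-methyl-3-oxo-2-oxabicyclo[2.2.2]oct-5-ene-6-carboxylate, formed in the flask in step 5 (racemic; the two bridgeheads are tied by the bicycle, one enantiomer drawn) | C[C@@]12CC(OC)(OC)[C@@](Cl)(C(=O)O1)C(O[Si](C)(C)C(C)(C)C)=C2C(=O)Oc3cc(C)c(C(=O)OC)c(O[Si](C)(C)C(C)(C)C)c3 | intermediate
12 | 3-(tert-butyldimethylsilyloxy)-4-(methoxycarbonyl)-5-methylphenyl 6-(tert-butyldimethylsilyloxy)-5-chloro-4,4-dimethoxy-2-methylcyclohexa-1,5-diene-1-carboxylate, formed in the flask in step 5 | CC1=C(C(=O)Oc2cc(C)c(C(=O)OC)c(O[Si](C)(C)C(C)(C)C)c2)C(O[Si](C)(C)C(C)(C)C)=C(Cl)C(OC)(OC)C1 | intermediate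
13 | methyl 2-(tert-butyldimethylsilyloxy)-4-{[2-(tert-butyldimethylsilyloxy)-3-chloro-4-methoxy-6-methylbenzoyl]oxy}-6-methylbenzoate | COC(=O)c1c(C)cc(OC(=O)c2c(C)cc(OC)c(Cl)c2O[Si](C)(C)C(C)(C)C)cc1O[Si](C)(C)C(C)(C)C | intermediate
14 | methyl 4-[(3-chloro-2-hydroxy-4-methoxy-6-methylbenzoyl)oxy]-2-hydroxy-6-methylbenzoate | COC(=O)c1c(C)cc(OC(=O)c2c(C)cc(OC)c(Cl)c2O)cc1O | target

**Count**

Total steps: 6. Longest linear sequence: 6 steps (1 → 4 → 7 → 8 → 9 → 13 → 14).

**Steps most likely to fail**

1. Step 5 (carries the label).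
 - What may go wrong: the donor silyloxy group at C4 may slow the cycloaddition so much that other processes win. These are loss of the silyl group from the vinylogous silyl ester to liberated methanol, and addition of the ketene acetal at C4 with displacement of silanolate.
 - Fallback: the pyrone is given up and the ester bond between the rings is made last, by known reactions only. It sets out from methyl orsellinate 1 as the phenol partner and comes back to the route at target 14.
 - Purchased 3,5-dimethoxytoluene F1 is lithiated between its two methoxy groups (n-BuLi, THF, 0 °C) and quenched with hexachloroethane to give 2-chloro-1,3-dimethoxy-5-methylbenzene F2.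
 - Rieche formylation (Cl2CHOMe, TiCl4, CH2Cl2) at one of the two equivalent free positions gives 3-chloro-2,4-dimethoxy-6-methylbenzaldehyde F3.
 - Pinnick oxidation (NaClO2, NaH2PO4, 2-methyl-2-butene) gives 3-chloro-2,4-dimethoxy-6-methylbenzoic acid F4.
 - Trifluoroacetic anhydride in toluene converts the acid into its mixed anhydride, which acylates the free 4-OH of 1 to give methyl 4-[(3-chloro-2,4-dimethoxy-6-methylbenzoyl)oxy]-2-hydroxy-6-methylbenzoate F5.
 - BCl3 in CH2Cl2 at −78 °C to 0 °C then cleaves only the methoxy group ortho to the ester carbonyl of ring B (chelation-directed demethylation) and gives 14.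

2. Step 2.
 - What may go wrong: the bis-acid chloride may acylate the ring A phenol or the enol oxygen instead of the enol carbon, and the hydrogen chloride formed may cleave the aryl acetoacetate before the ring closes.
 - Fallback: the order of events is changed so that no free phenol meets the acid chloride and only the pyrone hydroxyl is left to cap at the end. It sets out from 4 and comes back at 9.
 - The phenol of 4 is silylated (TBSCl, imidazole, CH2Cl2) to methyl 2-(tert-butyldimethylsilyloxy)-6-methyl-4-[(3-oxobutanoyl)oxy]benzoate F6.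
 - Malonyl dichloride should then give, through the C-malonylated acid chloride F7, the mono-silylated pyrone 3-(tert-butyldimethylsilyloxy)-4-(methoxycarbonyl)-5-methylphenyl 4-hydroxy-6-methyl-2-oxo-2H-pyran-5-carboxylate F8.
 - N-chlorosuccinimide chlorinates C3 to give 3-(tert-butyldimethylsilyloxy)-4-(methoxycarbonyl)-5-methylphenyl 3-chloro-4-hydroxy-6-methyl-2-oxo-2H-pyran-5-carboxylate F9, and TBSOTf with 2,6-lutidine silylates the pyrone hydroxyl to give 9.

3. Step 4.
 - What may go wrong: the silyl group may end on the lactone carbonyl oxygen (a 2-silyloxy-4-pyranone, which is no diene for step 5), and the vinylogous silyl ester may be lost to adventitious water during isolation.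
 - Fallback: the silyl ethers are replaced by stable methyl ethers and the oxygen functions are differentiated at the end. It sets out from 8 and comes back at 14.
 - Mitsunobu O-methylation of both hydroxyl groups of 8 (MeOH, PPh3, diisopropyl azodicarboxylate, THF) gives 3-methoxy-4-(methoxycarbonyl)-5-methylphenyl 3-chloro-4-methoxy-6-methyl-2-oxo-2H-pyran-5-carboxylate F10.
 - Heating with 10 as in step 5 should lead through the bridged lactone F11 and the gem-dimethoxycyclohexadiene F12 to methyl 4-[(3-chloro-2,4-dimethoxy-6-methylbenzoyl)oxy]-2-methoxy-6-methylbenzoate F13.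
 - BCl3 in CH2Cl2 at −78 °C to 0 °C cleaves the two methoxy groups that stand ortho to an ester carbonyl (C2 of ring B and C2 of ring A) and leaves the C4 methoxy group of ring B, which gives 14.

**Further compounds**

F1 | step 5 | 3,5-dimethoxytoluene (purchased) | COc1cc(C)cc(OC)c1
F2 | step 5 | 2-chloro-1,3-dimethoxy-5-methylbenzene | COc1cc(C)cc(OC)c1Cl
F3 | step 5 | 3-chloro-2,4-dimethoxy-6-methylbenzaldehyde | O=Cc1c(C)cc(OC)c(Cl)c1OC
F4 | step 5 | 3-chloro-2,4-dimethoxy-6-methylbenzoic acid | OC(=O)c1c(C)cc(OC)c(Cl)c1OC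
F5 | step 5 | methyl 4-[(3-chloro-2,4-dimethoxy-6-methylbenzoyl)oxy]-2-hydroxy-6-methylbenzoate | COC(=O)c1c(C)cc(OC(=O)c2c(C)cc(OC)c(Cl)c2OC)cc1O
F6 | step 2 | methyl 2-(tert-butyldimethylsilyloxy)-6-methyl-4-[(3-oxobutanoyl)oxy]benzoate | COC(=O)c1c(C)cc(OC(=O)CC(C)=O)cc1O[Si](C)(C)C(C)(C)C
F7 | step 2 | 3-(tert-butyldimethylsilyloxy)-4-(methoxycarbonyl)-5-methylphenyl 2-acetyl-5-chloro-3,5-dioxopentanoate (not isolated) | COC(=O)c1c(C)cc(OC(=O)C(C(C)=O)C(=O)CC(Cl)=O)cc1O[Si](C)(C)C(C)(C)C
F8 | step 2 | 3-(tert-butyldimethylsilyloxy)-4-(methoxycarbonyl)-5-methylphenyl 4-hydroxy-6-methyl-2-oxo-2H-pyran-5-carboxylate | CC1=C(C(=O)Oc2cc(C)c(C(=O)OC)c(O[Si](C)(C)C(C)(C)C)c2)C(O)=CC(=O)O1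
F9 | step 2 | 3-(tert-butyldimethylsilyloxy)-4-(methoxycarbonyl)-5-methylphenyl 3-chloro-4-hydroxy-6-methyl-2-oxo-2H-pyran-5-carboxylate | CC1=C(C(=O)Oc2cc(C)c(C(=O)OC)c(O[Si](C)(C)C(C)(C)C)c2)C(O)=C(Cl)C(=O)O1
F10 | step 4 | 3-methoxy-4-(methoxycarbonyl)-5-methylphenyl 3-chloro-4-methoxy-6-methyl-2-oxo-2H-pyran-5-carboxylate | CC1=C(C(=O)Oc2cc(C)c(C(=O)OC)c(OC)c2)C(OC)=C(Cl)C(=O)O1
F11 | step 4 | 3-methoxy-4-(methoxycarbonyl)-5-methylphenyl 4-chloro-5,8,8-trimethoxy-1-methyl-3-oxo-2-oxabicyclo[2.2.2]oct-5-ene-6-carboxylate (racemic, one enantiomer drawn, not isolated) | C[C@@]12CC(OC)(OC)[C@@](Cl)(C(=O)O1)C(OC)=C2C(=O)Oc3cc(C)c(C(=O)OC)c(OC)c3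
F12 | step 4 | 3-methoxy-4-(methoxycarbonyl)-5-methylphenyl 5-chloro-4,4,6-trimethoxy-2-methylcyclohexa-1,5-diene-1-carboxylate (not isolated) | CC1=C(C(=O)Oc2cc(C)c(C(=O)OC)c(OC)c2)C(OC)=C(Cl)C(OC)(OC)C1
F13 | step 4 | methyl 4-[(3-chloro-2,4-dimethoxy-6-methylbenzoyl)oxy]-2-methoxy-6-methylbenzoate | COC(=O)c1c(C)cc(OC(=O)c2c(C)cc(OC)c(Cl)c2OC)cc1OC
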